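(Readings and results were computed for an exercise; the scatter is artificial.)

Start from amounts: the flask holds 1.7 mM of free catalyst against 0.050 M of starting material, far less, so for much of the starting material to react each catalyst must go round many times. Counting those rounds is the reckoning here.

all flasks: starting material 0.050 M; free catalyst 1.7 mM
- grey: reagent 0.10 M (fed, over 2.0 h); run made earlier; the fed solution adds 1.0 times the starting volume
- green: reagent 0.40 M (fed, over 2.0 h); run made earlier; the fed solution adds 1.0 times the starting volume
- flask: reagent 0.200 M (fed, over 2.0 h); the fed solution adds 1.0 times the starting volume; time 30 h

- grey (time / h: starting material / %, product / %): 1.33: 96, 1; 2.50: 95, 6; 4.00: 93, 8; 6.00: 89, 9; 10.0: 80, 17; 20.0: 66, 31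
- green (time / h: starting material / %, product / %): 3.00: 94, 4; 6.00: 85, 13; 10.0: 76, 23; 12.0: 72, 25; 15.0: 66, 30; 20.0: 57, 42

(scatter of a reading: 1.5 percentage points)

1. part of the starting material that has reacted at 30 h
2. share of the unused reagent that is free and not bound as idle adduct, at 30 h

- amounts are per litre of the starting volume; all of the dose is in the solution fed
- the earlier runs were read with a standard deviation of 1.5 percentage points
- the earlier runs do not show how much of reagent is bound; that part of a forecast is a guess

Read both earlier runs at 20.0 h: grey keeps 66% of its starting material, green 57%. Taken as first-order decay, that is 0.0208 /h for grey and 0.0281 /h for green. The flask's c(reagent) is twice grey's and half of green's, so you take the geometric middle, 0.0242 /h.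

Now the ladder, fastest first. At the full charge of starting material I reckon one turnover at about 1.41 h, shorter than the feed of 2.0 h. The half-life of the starting material is far longer, 28.7 h. So I expect the flask to end its feed with about 4.84% reacted and then to creep, and the asked 30 h lies close to that reckoned half-life.

My first answer, as if the starting material stayed at its charge, is 72.5%. But if the fall is taken as a straight line, the average left is one minus half the answer, so put it back: 46.2%, then 55.7%, then 52.3%. I commit to that last figure, which makes 15.4 for N, the turnover number: starting material reacted per catalyst charged.

The forecast gives 53% (47% to 58%) reacted and 99.2% (98.8% to 99.8%) free, holding that “Bound reagent is about 0.67 mM, capped at 0.85 mM”.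

The flask gives 52.7% reacted and 90.7% free. At 30.0 h it holds 0.00808 M of idle adduct, more than its 0.850 mM of catalyst after dilution. The flask's count now reads 15.5 turnovers, and each releases one by-product, so about 0.0132 M of by-product has been made in the doubled volume, and the idle adduct draws on that.

    reagent + catalyst intermediate A → catalyst intermediate B (k = 0.460 /M/min)
    catalyst intermediate B ⇌ by-product + catalyst intermediate C (K = 0.0640 M, k = 0.123 /min)
    catalyst intermediate C → free catalyst + product (k = 0.0685 /min)
    starting material + free catalyst → catalyst intermediate A (k = 0.820 /M/min)
    reagent + by-product ⇌ idle adduct, settled at all times (K = 20.9 /M)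

Take the neighbour charged with 0.020 M of starting material. Assuming my reacted percentage there too, N in that neighbour is 6.15, hence about 0.00523 M of by-product made, free and bound together. Computed, that neighbour reacts 64.3%, which is 7.56 turnovers, holds 0.00414 M of idle adduct and leaves 95.6% of its unused reagent free.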